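**Retrosynthetic overview**
1. The last C–C bond is C3'–aryl of the chalcan chain, made by copper-catalysed opening of a terminal epoxide with a 2,4,6-tris(benzyloxy)phenyl Grignard reagent. All phenols and the flavan 3-OH travel as benzyl ethers and are freed together at the end.
2. The C8–C1' bond comes from SN2 opening (inversion) of a cis-3-arylglycidol at its benzylic carbon by the C8 Grignard reagent of an 8-bromoflavan. The cis epoxide geometry sets C1' against C2'.
3. The flavan stereocentres (2S,3S, cis) are set together by dynamic kinetic resolution hydrogenation of a racemic flavan-3-one, obtained by Nef reaction of a 3-nitroflavan.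
4. Ring C is closed on a pre-formed ring A in one flask: nitroaldol addition of a 2-(2-fluoroaryl)nitroethane to 3,4-bis(benzyloxy)benzaldehyde (ring B) makes C2–C3, then the C2 alkoxide displaces fluoride to make O1–C8a.
5. Enabling feature: C8a of ring A is meta to both ring-A oxygens (C5, C7) and ortho to the C4a side chain, so it can be carried as a C–F carbon within reach of a C2 alkoxide. C3 of ring C, which bears that ring's only hydroxyl, can be carried as a nitro-bearing carbon (nitronate nucleophile, later ketone and carbinol).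

Key step: step 5

Remark: the target is read as 2,3-cis (2S,3S) in the flavan unit and (1R,2S) in the propyl chain; flavan numbering (O1, C2, C3, C4, C4a, C5 to C8, C8a; rings A, B, C) is used for the flavan and C1' to C3' for the chain; 5-fluororesorcinol, 3,4-bis(benzyloxy)benzaldehyde and 1,3,5-tris(benzyloxy)benzene are taken as catalogue chemicals.

**Route**

Step 1
Reactants: 1 5-fluororesorcinol
Product: 2 1,3-bis(benzyloxy)-5-fluorobenzene
Conditions: BnBr (2.2 equiv), K2CO3, DMF, 60 °C
Reagents that add atoms: benzyl bromide BrCc1ccccc1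
Why: Williamson O-benzylation of both phenols under carbonate conditions (SN2 on benzyl bromide), with no stereocenter involved.

Step 2
Reactants: 2 1,3-bis(benzyloxy)-5-fluorobenzene
Product: 4 2,4-bis(benzyloxy)-6-fluorobenzaldehyde, via iminium salt 3 (not isolated)
Conditions: POCl3 (1.5 equiv), DMF, 0 → 60 °C; then ice–water
Reagents that add atoms: N,N-dimethylformamide CN(C)C=O; water O
Why: Vilsmeier–Haack formylation, an electrophilic aromatic substitution that should go to the position ortho to fluorine (para to one benzyloxy group, ortho to the other) and not to the more hindered position between the two benzyloxy groups, a minor regioisomer being removed at this stage.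

Step 3
Reactants: 4 2,4-bis(benzyloxy)-6-fluorobenzaldehyde
Product: 5 (E)-1,5-bis(benzyloxy)-3-fluoro-2-(2-nitroethenyl)benzene
Conditions: MeNO2, NH4OAc (cat.), 90 °C
Reagents that add atoms: nitromethane C[N+](=O)[O-]
Why: Henry condensation (nitroaldol addition and dehydration) that should give the conjugated (E)-nitroalkene as the thermodynamically preferred isomer.

Step 4
Reactants: 5 (E)-1,5-bis(benzyloxy)-3-fluoro-2-(2-nitroethenyl)benzene
Product: 6 1,5-bis(benzyloxy)-3-fluoro-2-(2-nitroethyl)benzene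
Conditions: NaBH4, THF–EtOH, 0 °C → rt
Reagents that add atoms: none
Why: Conjugate hydride reduction of the nitroalkene by borohydride in a protic medium, which leaves the benzyl ethers and the aryl fluoride untouched.

Step 5
Reactants: 6 1,5-bis(benzyloxy)-3-fluoro-2-(2-nitroethyl)benzene; 7 3,4-bis(benzyloxy)benzaldehyde
Product: 10 rac-5,7-bis(benzyloxy)-2-[3,4-bis(benzyloxy)phenyl]-3-nitrochromane, via nitroaldol adduct 8 (not isolated), via potassium nitronate 9 (not isolated)
Conditions: KOtBu (2.5 equiv), THF–DMSO (4:1), 0 °C, then 70 °C; then AcOH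
Reagents that add atoms: none
Why: Proposed new method: the potassium nitronate of 6 adds to aldehyde 7 (Henry reaction) and forms the C2–C3 bond, the second equivalent of base turns the adduct into its alkoxide–nitronate dianion, which can neither revert (a retro-nitroaldol would have to expel a doubly deprotonated nitroalkane) nor lose water, and on warming the C2 alkoxide displaces fluoride at C8a by addition–elimination and forms the O1–C8a bond. The closest known reactions are the nitroaldol addition itself and the base-mediated cyclisation of 1-aryl-3-(2-fluoroaryl)propan-1-ols to flavans by intramolecular SNAr; their union in one flask on a nitronate-bearing chain is the new element. Ring C closes as a six-membered ring by attack of O1 on the trigonal ipso carbon C8a (6-exo-trig with respect to the C8a–C8 π bond) through a Meisenheimer-type transition state whose charge falls on C8, C4a and C6, carbons that carry no oxygen, while the two meta benzyloxy groups assist by induction. C2 is formed without control and C3 is trigonal in the nitronate, so no stereochemistry is asked of this step; both centres are set in step 7. The selectivity needed is O-arylation by the alkoxide at the C–F carbon, secured because fluoride is the only good nucleofuge on ring A, the nitronate carbon could only close a four-membered ring and the nitronate oxygens are far weaker nucleophiles than the alkoxide. If the base instead removes the C8 proton and fluoride leaves, the aryne so formed is captured by the same tethered alkoxide at C8a and gives the same product.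

Step 6
Reactants: 10 rac-5,7-bis(benzyloxy)-2-[3,4-bis(benzyloxy)phenyl]-3-nitrochromane
Product: 12 rac-5,7-bis(benzyloxy)-2-[3,4-bis(benzyloxy)phenyl]chroman-3-one, via sodium nitronate 11 (not isolated)
Conditions: NaOMe (1.1 equiv), MeOH–THF, 0 °C; then aq. TiCl3 (4.5 equiv), NH4OAc buffer (pH about 5), 0 °C → rt
Reagents that add atoms: water O
Why: Reductive Nef reaction, in which the nitronate is reduced by TiCl3 to the imine and hydrolysed in the buffered medium to the ketone under conditions that spare benzyl ethers, C3 becoming trigonal and C2 staying racemic.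

Step 7
Reactants: 12 rac-5,7-bis(benzyloxy)-2-[3,4-bis(benzyloxy)phenyl]chroman-3-one
Product: 13 (2S,3S)-5,7-bis(benzyloxy)-2-[3,4-bis(benzyloxy)phenyl]chroman-3-ol
Conditions: the appropriate enantiomer of RuCl2[xylBINAP][DAIPEN] (1 mol %, matched diphosphine–diamine pair), KOtBu (10 mol %), H2 (20 atm), i-PrOH–toluene, 25 °C
Reagents that add atoms: none
Why: Noyori-type asymmetric hydrogenation with dynamic kinetic resolution of an α-aryl cyclic ketone, in which catalytic alkoxide epimerises C2 through the enolate faster than reduction and the chiral ruthenium hydride–diamine catalyst reduces one ketone enantiomer with hydride delivery anti to the C2 aryl group, so that C2 (S) and C3 (S, 2,3-cis) are both set by the catalyst (the catalyst enantiomer that gives (2S,3S)-13 is chosen by trial).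

Step 8
Reactants: 13 (2S,3S)-5,7-bis(benzyloxy)-2-[3,4-bis(benzyloxy)phenyl]chroman-3-ol
Product: 14 (2S,3S)-3,5,7-tris(benzyloxy)-2-[3,4-bis(benzyloxy)phenyl]chromane
Conditions: NaH, BnBr, Bu4NI (cat.), DMF, 0 °C → rt
Reagents that add atoms: benzyl bromide BrCc1ccccc1
Why: Williamson benzylation of the secondary alkoxide, in which no bond at a stereocenter is broken.

Step 9
Reactants: 14 (2S,3S)-3,5,7-tris(benzyloxy)-2-[3,4-bis(benzyloxy)phenyl]chromane
Product: 15 (2S,3S)-3,5,7-tris(benzyloxy)-2-[3,4-bis(benzyloxy)phenyl]-8-bromochromane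
Conditions: NBS (1.0 equiv), CH2Cl2, –78 °C → rt
Reagents that add atoms: N-bromosuccinimide O=C1CCC(=O)N1Br
Why: Electrophilic aromatic bromination, which on 5,7-dialkoxyflavans should go to C8 (flanked by O1 and the C7 ether) in preference to C6 and to the less activated catechol ring.

Step 10
Reactants: 7 3,4-bis(benzyloxy)benzaldehyde
Product: 16 methyl (Z)-3-[3,4-bis(benzyloxy)phenyl]prop-2-enoate
Conditions: (CF3CH2O)2P(O)CH2CO2Me, KN(SiMe3)2, 18-crown-6, THF, –78 °C
Reagents that add atoms: methyl [bis(2,2,2-trifluoroethoxy)phosphoryl]acetate COC(=O)CP(=O)(OCC(F)(F)F)OCC(F)(F)F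
Why: Still–Gennari olefination, whose electron-poor trifluoroethyl phosphonate under dissociating conditions (potassium base, crown ether) should eliminate kinetically to the (Z)-enoate.

Step 11
Reactants: 16 methyl (Z)-3-[3,4-bis(benzyloxy)phenyl]prop-2-enoate
Product: 17 methyl (2R,3R)-3-[3,4-bis(benzyloxy)phenyl]oxirane-2-carboxylate
Conditions: (R,R)-[N,N'-bis(3,5-di-tert-butylsalicylidene)cyclohexane-1,2-diaminato]MnCl (6 mol %), 4-phenylpyridine N-oxide, aq. NaOCl (pH 11.3), CH2Cl2, 0 °C
Reagents that add atoms: sodium hypochlorite [Na+].[O-]Cl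
Why: Jacobsen epoxidation of a cis-cinnamate ester, in which oxo transfer from the chiral manganese salen complex sets both epoxide carbons (the (R,R)-catalyst is the one expected to give the (2R,3R)-cis-glycidate) and the ester group keeps the electron-rich aryl epoxide from ionising.

Step 12
Reactants: 17 methyl (2R,3R)-3-[3,4-bis(benzyloxy)phenyl]oxirane-2-carboxylate
Product: 18 [(2S,3R)-3-[3,4-bis(benzyloxy)phenyl]oxiran-2-yl]methanol
Conditions: NaBH4, MeOH–THF, 0 °C
Reagents that add atoms: none
Why: Borohydride reduction of the α-oxygen-activated ester to the primary alcohol, which leaves the epoxide and its two stereocenters untouched (the C2 descriptor changes by priority only).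

Step 13
Reactants: 15 (2S,3S)-3,5,7-tris(benzyloxy)-2-[3,4-bis(benzyloxy)phenyl]-8-bromochromane; 18 [(2S,3R)-3-[3,4-bis(benzyloxy)phenyl]oxiran-2-yl]methanol
Product: 22 (2R,3R)-3-[3,4-bis(benzyloxy)phenyl]-3-[(2S,3S)-3,5,7-tris(benzyloxy)-2-[3,4-bis(benzyloxy)phenyl]chroman-8-yl]propane-1,2-diol, via chloromagnesium alkoxide 19 (not isolated), via aryllithium 20 (not isolated), via arylmagnesium bromide 21 (not isolated)
Conditions: 15, t-BuLi (2.0 equiv), THF, –78 °C; MgBr2·OEt2, –78 → –40 °C; then CuI (15 mol %) and 18 (deprotonated beforehand by i-PrMgCl, 1.0 equiv), –40 → 0 °C; aq. NH4Cl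
Reagents that add atoms: none
Why: Copper-catalysed ring opening of a 3-arylglycidol by an aryl Grignard reagent, which should attack the benzylic carbon C3 of the alkoxide-bound epoxide in an SN2 sense with inversion, so that the cis epoxide geometry fixes the (R)-diarylmethine next to the untouched carbinol, while bromine–lithium exchange makes the C8 nucleophile regiospecifically.

Step 14
Reactants: 22 (2R,3R)-3-[3,4-bis(benzyloxy)phenyl]-3-[(2S,3S)-3,5,7-tris(benzyloxy)-2-[3,4-bis(benzyloxy)phenyl]chroman-8-yl]propane-1,2-diol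
Product: 24 (2S,3S)-3,5,7-tris(benzyloxy)-2-[3,4-bis(benzyloxy)phenyl]-8-[(R)-[3,4-bis(benzyloxy)phenyl][(2R)-oxiran-2-yl]methyl]chromane, via primary tosylate 23 (not isolated)
Conditions: NaH (2.5 equiv), 1-(p-tolylsulfonyl)imidazole (1.05 equiv), THF, 0 °C → rt
Reagents that add atoms: none
Why: One-pot epoxide formation from a 1,2-diol, in which the primary alkoxide is sulfonylated selectively and the secondary alkoxide closes by 3-exo-tet displacement, with retention at the carbinol carbon because its C–O bond is kept.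

Step 15
Reactants: 25 1,3,5-tris(benzyloxy)benzene
Product: 26 2-bromo-1,3,5-tris(benzyloxy)benzene
Conditions: NBS (1.0 equiv), CH2Cl2, –20 → 0 °C
Reagents that add atoms: N-bromosuccinimide O=C1CCC(=O)N1Br
Why: Electrophilic monobromination of a symmetrical, highly activated arene whose three free positions are equivalent, held at one bromine by stoichiometry and low temperature.

Step 16
Reactants: 24 (2S,3S)-3,5,7-tris(benzyloxy)-2-[3,4-bis(benzyloxy)phenyl]-8-[(R)-[3,4-bis(benzyloxy)phenyl][(2R)-oxiran-2-yl]methyl]chromane; 26 2-bromo-1,3,5-tris(benzyloxy)benzene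
Product: 28 (1R,2S)-1-[3,4-bis(benzyloxy)phenyl]-1-[(2S,3S)-3,5,7-tris(benzyloxy)-2-[3,4-bis(benzyloxy)phenyl]chroman-8-yl]-3-[2,4,6-tris(benzyloxy)phenyl]propan-2-ol, via arylmagnesium bromide 27 (not isolated)
Conditions: 26, Mg, THF, 50 °C; then CuI (10 mol %), 24, –30 → 0 °C; aq. NH4Cl
Reagents that add atoms: none
Why: Copper-catalysed SN2 opening of the terminal epoxide at its CH2 carbon by the aryl Grignard reagent, which touches no stereocenter and releases the secondary alcohol of the chain.

Step 17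
Reactants: 28 (1R,2S)-1-[3,4-bis(benzyloxy)phenyl]-1-[(2S,3S)-3,5,7-tris(benzyloxy)-2-[3,4-bis(benzyloxy)phenyl]chroman-8-yl]-3-[2,4,6-tris(benzyloxy)phenyl]propan-2-ol
Product: 29 (2S,3S)-2-(3,4-dihydroxyphenyl)-8-[(1R,2S)-1-(3,4-dihydroxyphenyl)-2-hydroxy-3-(2,4,6-trihydroxyphenyl)propyl]chromane-3,5,7-triol (the target)
Conditions: H2 (1 atm), Pd(OH)2/C, THF–MeOH–H2O, rt
Reagents that add atoms: none
Why: Hydrogenolysis of all ten benzyl ethers over Pd(OH)2/C under conditions mild enough that the benzylic C2–O1 ether bond of ring C and the diarylmethine should persist.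

**Compound list**
1 | 5-fluororesorcinol (5-fluorobenzene-1,3-diol) | Oc1cc(O)cc(F)c1 | starting material
2 | 1,3-bis(benzyloxy)-5-fluorobenzene | Fc1cc(OCc2ccccc2)cc(OCc2ccccc2)c1 | intermediate
3 | [2,4-bis(benzyloxy)-6-fluorophenyl]methylidene-dimethyliminium chloride (not isolated) | C[N+](C)=Cc1c(F)cc(OCc2ccccc2)cc1OCc1ccccc1.[Cl-] | intermediate
4 | 2,4-bis(benzyloxy)-6-fluorobenzaldehyde | O=Cc1c(F)cc(OCc2ccccc2)cc1OCc1ccccc1 | intermediate
5 | (E)-1,5-bis(benzyloxy)-3-fluoro-2-(2-nitroethenyl)benzene | [O-][N+](=O)/C=C/c1c(F)cc(OCc2ccccc2)cc1OCc1ccccc1 | intermediate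
6 | 1,5-bis(benzyloxy)-3-fluoro-2-(2-nitroethyl)benzene | [O-][N+](=O)CCc1c(F)cc(OCc2ccccc2)cc1OCc1ccccc1 | intermediate
7 | 3,4-bis(benzyloxy)benzaldehyde | O=Cc1ccc(OCc2ccccc2)c(OCc2ccccc2)c1 | starting material
8 | 1-[3,4-bis(benzyloxy)phenyl]-3-[2,4-bis(benzyloxy)-6-fluorophenyl]-2-nitropropan-1-ol, present as its dipotassium alkoxide–nitronate, mixture of isomers (not isolated) | OC(c1ccc(OCc2ccccc2)c(OCc2ccccc2)c1)C([N+](=O)[O-])Cc1c(F)cc(OCc2ccccc2)cc1OCc1ccccc1 | intermediate
9 | potassium nitronate of 10, racemic at C2 (not isolated) | [K+].[O-][N+]([O-])=C1Cc2c(OCc3ccccc3)cc(OCc3ccccc3)cc2OC1c1ccc(OCc2ccccc2)c(OCc2ccccc2)c1 | intermediate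
10 | rac-5,7-bis(benzyloxy)-2-[3,4-bis(benzyloxy)phenyl]-3-nitrochromane, both C3 epimers | [O-][N+](=O)C1Cc2c(OCc3ccccc3)cc(OCc3ccccc3)cc2OC1c1ccc(OCc2ccccc2)c(OCc2ccccc2)c1 | intermediate
11 | sodium nitronate of 10, racemic at C2 (not isolated) | [Na+].[O-][N+]([O-])=C1Cc2c(OCc3ccccc3)cc(OCc3ccccc3)cc2OC1c1ccc(OCc2ccccc2)c(OCc2ccccc2)c1 | intermediate
12 | rac-5,7-bis(benzyloxy)-2-[3,4-bis(benzyloxy)phenyl]chroman-3-one | O=C1Cc2c(OCc3ccccc3)cc(OCc3ccccc3)cc2OC1c1ccc(OCc2ccccc2)c(OCc2ccccc2)c1 | intermediate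
13 | (2S,3S)-5,7-bis(benzyloxy)-2-[3,4-bis(benzyloxy)phenyl]chroman-3-ol (tetra-O-benzyl-ent-epicatechin) | c1c(OCc3ccccc3)cc(OCc3ccccc3)c2c1O[C@@H](c1ccc(OCc3ccccc3)c(OCc3ccccc3)c1)[C@@H](O)C2 | intermediate
14 | (2S,3S)-3,5,7-tris(benzyloxy)-2-[3,4-bis(benzyloxy)phenyl]chromane | c1c(OCc3ccccc3)cc(OCc3ccccc3)c2c1O[C@@H](c1ccc(OCc3ccccc3)c(OCc3ccccc3)c1)[C@@H](OCc1ccccc1)C2 | intermediate
15 | (2S,3S)-3,5,7-tris(benzyloxy)-2-[3,4-bis(benzyloxy)phenyl]-8-bromochromane | Brc1c(OCc3ccccc3)cc(OCc3ccccc3)c2c1O[C@@H](c1ccc(OCc3ccccc3)c(OCc3ccccc3)c1)[C@@H](OCc1ccccc1)C2 | intermediate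
16 | methyl (Z)-3-[3,4-bis(benzyloxy)phenyl]prop-2-enoate | COC(=O)/C=C\c1ccc(OCc2ccccc2)c(OCc2ccccc2)c1 | intermediate
17 | methyl (2R,3R)-3-[3,4-bis(benzyloxy)phenyl]oxirane-2-carboxylate (cis) | COC(=O)[C@@H]1O[C@@H]1c1ccc(OCc2ccccc2)c(OCc2ccccc2)c1 | intermediate
18 | [(2S,3R)-3-[3,4-bis(benzyloxy)phenyl]oxiran-2-yl]methanol (cis) | OC[C@@H]1O[C@@H]1c1ccc(OCc2ccccc2)c(OCc2ccccc2)c1 | intermediate
19 | chloromagnesium alkoxide of 18 (not isolated) | Cl[Mg]OC[C@@H]1O[C@@H]1c1ccc(OCc2ccccc2)c(OCc2ccccc2)c1 | intermediate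
20 | [(2S,3S)-3,5,7-tris(benzyloxy)-2-[3,4-bis(benzyloxy)phenyl]chroman-8-yl]lithium (not isolated) | [Li]c1c(OCc3ccccc3)cc(OCc3ccccc3)c2c1O[C@@H](c1ccc(OCc3ccccc3)c(OCc3ccccc3)c1)[C@@H](OCc1ccccc1)C2 | intermediate
21 | [(2S,3S)-3,5,7-tris(benzyloxy)-2-[3,4-bis(benzyloxy)phenyl]chroman-8-yl]magnesium bromide (not isolated) | Br[Mg]c1c(OCc3ccccc3)cc(OCc3ccccc3)c2c1O[C@@H](c1ccc(OCc3ccccc3)c(OCc3ccccc3)c1)[C@@H](OCc1ccccc1)C2 | intermediate
22 | (2R,3R)-3-[3,4-bis(benzyloxy)phenyl]-3-[(2S,3S)-3,5,7-tris(benzyloxy)-2-[3,4-bis(benzyloxy)phenyl]chroman-8-yl]propane-1,2-diol | OC[C@H](O)[C@H](c1ccc(OCc2ccccc2)c(OCc2ccccc2)c1)c1c(OCc2ccccc2)cc(OCc2ccccc2)c2c1O[C@@H](c1ccc(OCc3ccccc3)c(OCc3ccccc3)c1)[C@@H](OCc1ccccc1)C2 | intermediate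
23 | 1-O-(p-tolylsulfonyl) derivative of diol 22 (not isolated) | Cc1ccc(cc1)S(=O)(=O)OC[C@H](O)[C@H](c1ccc(OCc2ccccc2)c(OCc2ccccc2)c1)c1c(OCc2ccccc2)cc(OCc2ccccc2)c2c1O[C@@H](c1ccc(OCc3ccccc3)c(OCc3ccccc3)c1)[C@@H](OCc1ccccc1)C2 | intermediate
24 | (2S,3S)-3,5,7-tris(benzyloxy)-2-[3,4-bis(benzyloxy)phenyl]-8-[(R)-[3,4-bis(benzyloxy)phenyl][(2R)-oxiran-2-yl]methyl]chromane | C1O[C@@H]1[C@H](c1ccc(OCc2ccccc2)c(OCc2ccccc2)c1)c1c(OCc2ccccc2)cc(OCc2ccccc2)c2c1O[C@@H](c1ccc(OCc3ccccc3)c(OCc3ccccc3)c1)[C@@H](OCc1ccccc1)C2 | intermediate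
25 | 1,3,5-tris(benzyloxy)benzene | c1c(OCc2ccccc2)cc(OCc2ccccc2)cc1OCc1ccccc1 | starting material
26 | 2-bromo-1,3,5-tris(benzyloxy)benzene | Brc1c(OCc2ccccc2)cc(OCc2ccccc2)cc1OCc1ccccc1 | intermediate
27 | [2,4,6-tris(benzyloxy)phenyl]magnesium bromide (not isolated) | Br[Mg]c1c(OCc2ccccc2)cc(OCc2ccccc2)cc1OCc1ccccc1 | intermediate
28 | (1R,2S)-1-[3,4-bis(benzyloxy)phenyl]-1-[(2S,3S)-3,5,7-tris(benzyloxy)-2-[3,4-bis(benzyloxy)phenyl]chroman-8-yl]-3-[2,4,6-tris(benzyloxy)phenyl]propan-2-ol (deca-O-benzyl ether of the target) | c1(OCc4ccccc4)cc(OCc4ccccc4)c(C[C@H](O)[C@H](c2ccc(OCc4ccccc4)c(OCc4ccccc4)c2)c2c(OCc4ccccc4)cc(OCc4ccccc4)c3c2O[C@@H](c2ccc(OCc4ccccc4)c(OCc4ccccc4)c2)[C@@H](OCc4ccccc4)C3)c(OCc4ccccc4)c1 | intermediate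
29 | (2S,3S)-2-(3,4-dihydroxyphenyl)-8-[(1R,2S)-1-(3,4-dihydroxyphenyl)-2-hydroxy-3-(2,4,6-trihydroxyphenyl)propyl]chromane-3,5,7-triol (the target natural product) | Oc1cc(O)c(C[C@H](O)[C@H](c2ccc(O)c(O)c2)c2c(O)cc(O)c3c2O[C@@H](c2ccc(O)c(O)c2)[C@@H](O)C3)c(O)c1 | target

**Count and risks**
Total step count: 17. Longest linear sequence: 13 steps (steps 1 to 9, 13, 14, 16, 17).

Steps most likely to fail:

1. Step 5 (proposed new method). The nitroaldol equilibrium may stay on the side of the components, or the adduct may lose water before the second deprotonation. Fluoride displacement on a ring without a conjugating acceptor may also be slow enough for base-induced decay of the aldehyde to compete. The fallback uses the known 3-nitrochromene synthesis and closes ring C through other bonds. It sets out from aldehyde 4: hydroxide displaces the aldehyde-activated fluoride (KOH, DMSO–H2O, 80 °C) to give 2,4-bis(benzyloxy)-6-hydroxybenzaldehyde F1. Aldehyde 7 is condensed with nitromethane (NH4OAc, 90 °C) to (E)-1,2-bis(benzyloxy)-4-(2-nitroethenyl)benzene F2. F1 and F2 are joined with DABCO (oxa-Michael addition, nitroaldol closure, dehydration) to rac-5,7-bis(benzyloxy)-2-[3,4-bis(benzyloxy)phenyl]-3-nitro-2H-chromene F3. Conjugate reduction with NaBH4 then gives 10, where the route is rejoined.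

2. Step 13. Transmetalation and attack by the doubly ortho-substituted aryl nucleophile may be sluggish, attack may go to C2 of the glycidol, or the electron-rich benzylic epoxide carbon may ionise and lose stereospecificity. The fallback sets out from 14 (the flavan before bromination) and glycidol 18. In hexafluoroisopropanol, which activates the epoxide by hydrogen bonding, ring A of 14 should attack the benzylic epoxide carbon through C8 in a Friedel–Crafts sense with inversion and give diol 22 directly, where the route is rejoined. This replaces the organometallic nucleophile by an electrophilic aromatic substitution and makes no new compound (F0).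

3. Step 7. Enantioface discrimination may be insufficient for a ketone flanked by two sp3 carbons, or epimerisation at C2 may be slower than reduction, which would leave a simple kinetic resolution. The fallback sets out from ketone 12: LiBH(s-Bu)3 in THF at –78 °C, which delivers hydride anti to the C2 aryl group, should give rac-cis-5,7-bis(benzyloxy)-2-[3,4-bis(benzyloxy)phenyl]chroman-3-ol F4. Its enantiomers are separated by preparative chromatography on a chiral stationary phase, and the (2S,3S) enantiomer is 13, where the route is rejoined.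

Further compounds
F1 | step 5 | 2,4-bis(benzyloxy)-6-hydroxybenzaldehyde | O=Cc1c(O)cc(OCc2ccccc2)cc1OCc1ccccc1
F2 | step 5 | (E)-1,2-bis(benzyloxy)-4-(2-nitroethenyl)benzene | [O-][N+](=O)/C=C/c1ccc(OCc2ccccc2)c(OCc2ccccc2)c1
F3 | step 5 | rac-5,7-bis(benzyloxy)-2-[3,4-bis(benzyloxy)phenyl]-3-nitro-2H-chromene | [O-][N+](=O)C1=Cc2c(OCc3ccccc3)cc(OCc3ccccc3)cc2OC1c1ccc(OCc2ccccc2)c(OCc2ccccc2)c1
F0 | step 13 | none | none
F4 | step 7 | rac-cis-5,7-bis(benzyloxy)-2-[3,4-bis(benzyloxy)phenyl]chroman-3-ol, (2S,3S) and (2R,3R) | c1c(OCc3ccccc3)cc(OCc3ccccc3)c2c1O[C@@H](c1ccc(OCc3ccccc3)c(OCc3ccccc3)c1)[C@@H](O)C2.c1c(OCc3ccccc3)cc(OCc3ccccc3)c2c1O[C@H](c1ccc(OCc3ccccc3)c(OCc3ccccc3)c1)[C@H](O)C2
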